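The numbers of this flask were set for the occasion; what happens was integrated by code.

One unit of E held in a link E.G is what I follow through these flasks.

| flask | E | G | time | remark |
|---|---|---|---|---|
| larch | 0.29 M | 0.950 equiv (fed, over 3.00 h) | 3.0 h | all but G at the start; G goes in evenly over 3.00 h, the run ends at 3.0 h |
| cedar | 0.29 M | 0.950 equiv | 3.0 h | everything together in a closed stirred flask, run for 3.0 h |
| alder | 0.29 M | 0.950 equiv |  | one stirred flow tank at steady state, fed with the mixture as stated, mean residence time 3.0 h |
| ash | 0.29 M (fed, over 3.00 h) | 0.950 equiv | 3.0 h | all but E at the start; E goes in evenly over 3.00 h, the run ends at 3.0 h |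

    E + E.G → E.E.G (k1 = 0.126 L mol⁻¹ min⁻¹)
    2 G → G2 (k2 = 0.142 L mol⁻¹ min⁻¹)
    E.G ⇌ Q (K3 = 1.7, k3 = 0.00117 min⁻¹)
    E + G → E.G (k4 = 0.807 L mol⁻¹ min⁻¹)

* the set-up with the highest share of E.G in all that became E.G or Q or E.E.G, at the outlet or at the end ("none" if the first two lie within 2 percentage points) (larch / cedar / alder / ash / none)
* share of E.G in all that became E.G or Q or E.E.G, at the outlet or at the end, larch
* share of E.G in all that became E.G or Q or E.E.G, at the outlet or at the end, cedar
* share of E.G in all that became E.G or Q or E.E.G, at the outlet or at the end, alder
* share of E.G in all that became E.G or Q or E.E.G, at the outlet or at the end, ash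

- percent here means E units held: one E.E.G counts as two
- a step written with two of one species runs at k times the square of its concentration and takes two of it each time
- the stated concentrations are those of everything mixed, before any reaction; amounts are the same in each set-up
- the feed brings no volume worth counting
- run time (larch): 3.0 h

Free E attacks a link as a first-order decay with rate constant k[E], k being 0.126 L mol⁻¹ min⁻¹ (pseudo-first-order). So I reckon the fraction of links left, f = exp(−X), with X the time integral of k[E]. One E.E.G counts as two units of E, so, with the drift to Q neglected, my estimate of the asked share is f/(2−f). If free E ramps from nothing to a level c over the dose, X is w·c. The exposure constant w = 11.3 L mol⁻¹, k times half the dose time, turns an end level of E into a fraction left.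

The first setting is who is dosed. In ash, E goes into G, and the pairing half-life of G, 0.213 h, is short against the dose, so I date the links of ash to the early dose. Counting the whole charge as free gives X = 3.29, leaving 3.73% of the links, a share of 1.90%. In larch, G goes into E: the oldest link faces that same X and the youngest none, so I put larch above ash. In cedar, E and G fall together, the half-life of E against G being 0.052 h. Neglecting pairing, X is the selectivity factor 0.156 times the logarithm of 43.1, which is 0.588, leaving 55.6% of the links, a share of 38.5%, more than ash. I leave the tank alder unreckoned, since I have no free E for it by hand.

The second setting is time. In cedar, X grows with the logarithm of time, and the drift to Q has a forward half-life of 9.9 h, long against the run. The third is concentration: in ash, X scales with c, so a weaker charge should keep more.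

The forecast names cedar, with 34% for larch, 39% for cedar, 35.4% for alder and 19% for ash, above my share for ash, holding that “most of the G dimerises within the first hour”.

The simulation names cedar: larch 30.2%, cedar 40.7%, alder 35.4%, ash 12.7%. A neighbour flask, like ash but with 0.12 M of E, takes the same reckoning: X = 1.36, leaving 25.6% of the links, a share of 14.7%, more than the 1.90% I had for ash. The neighbour gives a share of 39.4%, higher than the 12.7% of ash, and it ends with 19.6% of its E charge as E.G.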